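## The problem

The target 19 is (1R,2S)-1-(3,4-dimethoxyphenyl)-6,7-dimethoxy-2,3-dimethyl-1,2-dihydronaphthalene. A dimethoxybenzo ring A is fused to a six-membered ring B that carries the 3,4-dimethoxyphenyl group at C1, methyl groups at C2 and C3, and a C3=C4 double bond conjugated with ring A. There are only two stereocentres, the diarylmethine C1 (R) and the neighbouring C2 (S), with aryl and methyl trans. No third centre can relay chirality, so the absolute configuration at C1 must come from an auxiliary, a ligand or a catalyst. C1 can then control C2, because a reagent approaching C2 meets the C1 aryl group on one face. Apart from four aryl methyl ethers and the styrene the molecule has no functional group, so whatever activates ring B must be removed without trace. The 1,2-dihydronaphthalene is fragile: it is one dehydrogenation or one elimination away from a naphthalene, and acid or strong base can move the double bond and erase C2 (or, through the doubly benzylic C1–H, C1). The electron-rich rings also exclude strong electrophiles and oxidants late in the route. The enabling feature is that C1–C4 with ring A form a naphthalene that has taken up an aryl anion at C1 and a methyl cation at C2. A naphthalene with an electron-withdrawing, lithium-binding group at C2 can accept exactly this pair and keep C3=C4.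

## Retrosynthesis

**19 from 18.** The C2–H bond of 19 is traced back to a C2–CHO bond in aldehyde 18. This puts an acyl carbon on C2, which is what turns ring B into an acceptor. It also makes C2 quaternary, so that after the key step it can neither epimerise nor let the double bond slip into conjugation with the carbonyl group. The neighbouring choice, keeping the acyl carbon as the future C2 methyl, would leave an acidic, allylic C2–H through several steps. The forward reaction must replace CHO by H with retention at an allylic quaternary carbon, without alkene migration or aromatisation.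

**18 from 15 (through 16 and 17).** The formyl group is the unmasked form of the oxazoline in 15. An oxazoline is preferred to an ester or amide because it resists 1,2-attack by organolithiums, binds lithium at nitrogen and carries the stereocontrolling tert-butyl group. The forward sequence (N-methylation to 16, hydride reduction to 17, mild hydrolysis) must spare the styrene and the C1–H.

**15 from 11 and 13 (key disconnection).** The C1–aryl and C2–CH3 bonds are cut together. Both stereocentres disappear and the precursor is the flat naphthyl oxazoline 11, with aryllithium 13 and a methyl electrophile as partners. Cuts inside ring B (for example C1–C8a by Friedel–Crafts closure) would require an acyclic chain with both stereocentres already set. The forward reaction must add 13 to C1 of 11 on one face, then methylate the aza-enolate 14 at C2 anti to the new aryl group. Aryllithium 13 comes from bromide 12 by halogen–lithium exchange.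

**11 from 6 and 7 (through 8, 9 and 10).** The oxazoline C–O and C–N bonds are cut back to naphthoic acid 6 and (R)-tert-leucinol 7. Amide 9 is formed through acid chloride 8 and closed through chloro amide 10. These are routine operations that do not touch the stereocentre of 7.

**6 from 5, 4, and 1 with 2.** Acid 6 comes from ester 5, and 5 from the 1,4-dihydronaphthalene 4 by dehydrogenation. Ring B of 4 is cut at C1–C2 and C3–C4 (the two benzylic–vinylic bonds) into o-quinodimethane 3, released from dibromide 1, and methyl but-2-ynoate 2. The diene is symmetrical, so there is no regiochemical question, and the alkyne dienophile gives a product only one mild oxidation away from the naphthalene. Classical Friedel–Crafts routes to 5 would need about twice as many steps.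

## Roads not taken

**Alternative 1:** Ring A is cut at C4a–C5 and C8–C8a. The forward key step is a Diels–Alder reaction of 2,3-dimethoxybuta-1,3-diene A3 with the enone double bond of the all-trans cyclohexenone A2, under mild Lewis acid catalysis or heat, to give the cis-fused adduct A1. Ring A would then be dehydrogenated to the arene, and the ketone reduced and dehydrated to give C3=C4.
- Merits: the oxygenation of ring A arrives in a cheap symmetrical diene, there is no regiochemical issue, and no auxiliary or one-carbon excision is needed. In these respects it is better than the chosen plan.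
- Weak points: A2 already holds three contiguous stereocentres that must be made enantioselectively, so the real problem is only moved. One of those centres (the future C3) and both ring-fusion centres of A1 are destroyed later. A γ-aryl cyclohexenone is a poor dienophile and the bis(enol ether) diene is acid-labile. The final dehydration passes through a benzylic cation next to the fragile C1–H.
- Comparison: the chosen plan sets both stereocentres in one operation from a flat naphthalene that is made in five simple steps.

**Alternative 2:** Ring B is cut at C1–C8a and C4–C4a. Fluoride-induced aryne generation from silyl triflate A5 in the presence of 3,4-dimethylfuran A6 gives the meso oxabicycle A4 in a single step from purchasable partners.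
- Merits: up to A4 this is the shortest route of all, and a catalytic desymmetrisation could replace the stoichiometric auxiliary of the chosen plan. On step count and chirality economy it is superior.
- Weak points: A4 contains neither the aryl group nor any stereocentre of the target. An enantioselective reductive ring opening would have to deliver hydride to a methyl-bearing carbon of a tetrasubstituted alkene to reach dihydronaphthalenol A7, which is outside the usual scope of such openings. The hydroxyl of A7 would then be exchanged for aryl by Friedel–Crafts reaction with veratrole A8 through a C1 cation. That cation loses the C1 configuration, and its easiest fate is proton loss to a naphthalene.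
- Comparison: the chosen plan forms the C1–aryl bond by nucleophilic addition under auxiliary control and never generates a cation at C1.

**Alternative 3:** Rings A and B are cut together at C4a–C8a, C5–C6 and C7–C8. A cobalt-mediated [2+2+2] cycloaddition of the (Z)-enediyne A10 with diborylethyne A11, under irradiation and heat, would give the bis-boronate A9. Oxidation of both C–B bonds to catechol A12 and double O-methylation would finish the synthesis.
- Merits: three C–C bonds and two rings form in one step, and no stereocentre is created during ring formation. In bonds per step it surpasses the chosen plan.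
- Weak points: A10 is harder to make than the target. It has two adjacent acyclic stereocentres, one of them a propargylic and benzylic C–H prone to epimerisation and alkyne–allene isomerisation, and a Z-trisubstituted enyne. Terminal diynes also self-trimerise. The methoxy groups of ring A, which cost nothing in the chosen plan, need two extra steps through the air-sensitive A12.
- Comparison: the chosen plan offers accessible precursors and a key step that has close precedent as a reaction type.

Key step: step 6

Assumption: the (4R)-tert-butyl oxazoline is taken to direct the aryl group to the C1 face that gives the (1R) configuration drawn for 15 (this sense rests on analogy and is not settled here by an unambiguous model), and dibromide 1 is treated as a catalogue compound.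

Step 1
Reactants: 1 1,2-bis(bromomethyl)-4,5-dimethoxybenzene; 2 methyl but-2-ynoate
Product: 4 methyl 6,7-dimethoxy-3-methyl-1,4-dihydronaphthalene-2-carboxylate, via 4,5-dimethoxy-o-quinodimethane 3 (not isolated)
Conditions: NaI (4 equiv.), DMF, 70 °C; 1 added slowly to 2 (5 equiv.)
Reagents that add atoms: none
Why: Iodide-induced 1,4-elimination of the bis-benzylic dibromide releases o-quinodimethane 3, which is trapped by the acetylenic ester in a Diels–Alder reaction; the diene is symmetrical, so only one adduct can form, and slow addition of 1 into excess 2 keeps 3 dilute and limits its dimerisation.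

Step 2
Reactants: 4 methyl 6,7-dimethoxy-3-methyl-1,4-dihydronaphthalene-2-carboxylate
Product: 5 methyl 6,7-dimethoxy-3-methylnaphthalene-2-carboxylate
Conditions: DDQ (1.1 equiv.), PhMe, rt to 60 °C
Reagents that add atoms: none
Why: Quinone dehydrogenation of a 1,4-dihydronaphthalene (hydride abstraction from a benzylic CH2 activated by the para methoxy group, then proton loss) is driven by aromatisation and needs no forcing conditions.

Step 3
Reactants: 5 methyl 6,7-dimethoxy-3-methylnaphthalene-2-carboxylate
Product: 6 6,7-dimethoxy-3-methylnaphthalene-2-carboxylic acid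
Conditions: NaOH, MeOH/THF/H2O, 65 °C; then aq. HCl
Reagents that add atoms: sodium hydroxide, [Na+].[OH-]
Why: Saponification of an aryl methyl ester; the single ortho methyl group slows but does not block acyl substitution at this temperature.

Step 4
Reactants: 6 6,7-dimethoxy-3-methylnaphthalene-2-carboxylic acid; 7 (R)-tert-leucinol
Product: 9 N-[(2R)-1-hydroxy-3,3-dimethylbutan-2-yl]-6,7-dimethoxy-3-methylnaphthalene-2-carboxamide, via acid chloride 8 (not isolated)
Conditions: (COCl)2, cat. DMF, CH2Cl2, 0 °C to rt; evaporate; then 7, Et3N, CH2Cl2, 0 °C to rt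
Reagents that add atoms: none
Why: Acid chloride formation followed by N-acylation of the amino alcohol; the amine is far more nucleophilic than the neopentyl-type hydroxyl, and the stereocentre of 7 is not involved.

Step 5
Reactants: 9 N-[(2R)-1-hydroxy-3,3-dimethylbutan-2-yl]-6,7-dimethoxy-3-methylnaphthalene-2-carboxamide
Product: 11 (4R)-4-tert-butyl-2-(6,7-dimethoxy-3-methylnaphthalen-2-yl)-4,5-dihydro-1,3-oxazole, via chloro amide 10 (not isolated)
Conditions: SOCl2, CH2Cl2, 0 °C to rt; evaporate; then NaOH, MeOH/H2O, rt
Reagents that add atoms: none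
Why: The primary alcohol is converted into the chloride, and base then closes the ring by 5-exo-tet O-alkylation of the amide (cyclodehydration of a β-hydroxy amide to a 2-oxazoline); substitution occurs at the CH2 group, so the C4 stereocentre is untouched.

Step 6
Reactants: 11 (4R)-4-tert-butyl-2-(6,7-dimethoxy-3-methylnaphthalen-2-yl)-4,5-dihydro-1,3-oxazole; 12 4-bromo-1,2-dimethoxybenzene
Product: 15 (4R)-4-tert-butyl-2-[(1R,2R)-1-(3,4-dimethoxyphenyl)-6,7-dimethoxy-2,3-dimethyl-1,2-dihydronaphthalen-2-yl]-4,5-dihydro-1,3-oxazole, via 3,4-dimethoxyphenyllithium 13 (not isolated), via lithium aza-enolate 14 (not isolated)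
Conditions: 12, t-BuLi (2 equiv.), THF, −78 °C; then 11, THF, −78 to −40 °C; then MeI (5 equiv.), −78 °C to rt
Reagents that add atoms: iodomethane, CI
Why: Bromine–lithium exchange gives 13, which binds the oxazoline nitrogen of 11 (held s-cis to C1) and transfers its aryl group to C1 in a 1,4-addition across the C1=C2–C=N unit, the only site whose attack leaves ring A aromatic; the resulting extended aza-enolate 14 is then alkylated by iodomethane at its α-carbon C2. The closest known reaction type is the tandem addition of an organolithium and an alkyl halide to a chiral 2-naphthyl oxazoline. No ring is closed; two C–C bonds and two stereocentres are formed. C1 is set by the auxiliary: the C4 tert-butyl group makes the two faces of the nitrogen-bound aryllithium unequal, so that aryl transfer occurs on one face only (taken as the face giving 1R). C2 is set by C1: the pseudoaxial aryl group shields its own face of the planar aza-enolate, so iodomethane enters anti and methyl ends trans to aryl, with the oxazoline cis to it. The step needs addition in preference to lateral deprotonation of the C3 methyl group, which the modest basicity of an aryllithium and the low temperature favour. It also needs methylation at C2 and not at C4, which lithium held at nitrogen next to C2 and the small electrophile favour. Two equivalents of t-BuLi are used so that no primary alkyl bromide is left to compete with iodomethane.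

Step 7
Reactants: 15 (4R)-4-tert-butyl-2-[(1R,2R)-1-(3,4-dimethoxyphenyl)-6,7-dimethoxy-2,3-dimethyl-1,2-dihydronaphthalen-2-yl]-4,5-dihydro-1,3-oxazole
Product: 17 (4R)-4-tert-butyl-2-[(1R,2R)-1-(3,4-dimethoxyphenyl)-6,7-dimethoxy-2,3-dimethyl-1,2-dihydronaphthalen-2-yl]-3-methyl-1,3-oxazolidine, via N-methyloxazolinium triflate 16 (not isolated)
Conditions: MeOTf, CH2Cl2, rt; evaporate; then NaBH4, THF/MeOH, 0 °C
Reagents that add atoms: methyl trifluoromethanesulfonate, COS(=O)(=O)C(F)(F)F
Why: N-Alkylation turns the inert oxazoline into an iminium-type salt that borohydride reduces at the C=N carbon only (reductive oxazoline cleavage, first two stages); the aminal carbon forms as a mixture of epimers, which is of no consequence, and the styrene and aryl ethers are inert to both reagents.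

Step 8
Reactants: 17 (4R)-4-tert-butyl-2-[(1R,2R)-1-(3,4-dimethoxyphenyl)-6,7-dimethoxy-2,3-dimethyl-1,2-dihydronaphthalen-2-yl]-3-methyl-1,3-oxazolidine
Product: 18 (1R,2R)-1-(3,4-dimethoxyphenyl)-6,7-dimethoxy-2,3-dimethyl-1,2-dihydronaphthalene-2-carbaldehyde
Conditions: (CO2H)2, THF/H2O, rt
Reagents that add atoms: water, O
Why: Mild acid hydrolysis of the N,O-acetal releases the aldehyde and the N-methyl amino alcohol; C2 is quaternary and cannot epimerise, and the weak acid leaves the styrene and C1–H alone.

Step 9
Reactants: 18 (1R,2R)-1-(3,4-dimethoxyphenyl)-6,7-dimethoxy-2,3-dimethyl-1,2-dihydronaphthalene-2-carbaldehyde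
Product: 19 (1R,2S)-1-(3,4-dimethoxyphenyl)-6,7-dimethoxy-2,3-dimethyl-1,2-dihydronaphthalene
Conditions: RhCl(PPh3)3 (1.2 equiv.), degassed PhMe, 110 °C
Reagents that add atoms: none
Why: Tsuji–Wilkinson decarbonylation: oxidative addition of the formyl C–H bond to monovalent rhodium, migration of the alkyl group from CO to rhodium and C–H reductive elimination all occur with retention, so hydrogen takes the place of the formyl carbon cis to the aryl group and the trans aryl/methyl relation is kept; CO stays on rhodium, hence the stoichiometric amount.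

## Compound list

1 | 1,2-bis(bromomethyl)-4,5-dimethoxybenzene | COc1cc(CBr)c(CBr)cc1OC | starting material
2 | methyl but-2-ynoate | CC#CC(=O)OC | starting material
3 | 2,3-dimethoxy-5,6-dimethylidenecyclohexa-1,3-diene (4,5-dimethoxy-o-quinodimethane; formed in the flask) | COC1=CC(=C)C(=C)C=C1OC | intermediate
4 | methyl 6,7-dimethoxy-3-methyl-1,4-dihydronaphthalene-2-carboxylate | COC(=O)C1=C(C)Cc2cc(OC)c(OC)cc2C1 | intermediate
5 | methyl 6,7-dimethoxy-3-methylnaphthalene-2-carboxylate | COC(=O)c1cc2cc(OC)c(OC)cc2cc1C | intermediate
6 | 6,7-dimethoxy-3-methylnaphthalene-2-carboxylic acid | Cc1cc2cc(OC)c(OC)cc2cc1C(=O)O | intermediate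
7 | (R)-tert-leucinol, (2R)-2-amino-3,3-dimethylbutan-1-ol | N[C@@H](CO)C(C)(C)C | starting material
8 | 6,7-dimethoxy-3-methylnaphthalene-2-carbonyl chloride (formed in the flask) | Cc1cc2cc(OC)c(OC)cc2cc1C(=O)Cl | intermediate
9 | N-[(2R)-1-hydroxy-3,3-dimethylbutan-2-yl]-6,7-dimethoxy-3-methylnaphthalene-2-carboxamide | Cc1cc2cc(OC)c(OC)cc2cc1C(=O)N[C@@H](CO)C(C)(C)C | intermediate
10 | N-[(2R)-1-chloro-3,3-dimethylbutan-2-yl]-6,7-dimethoxy-3-methylnaphthalene-2-carboxamide (formed in the flask) | Cc1cc2cc(OC)c(OC)cc2cc1C(=O)N[C@@H](CCl)C(C)(C)C | intermediate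
11 | (4R)-4-tert-butyl-2-(6,7-dimethoxy-3-methylnaphthalen-2-yl)-4,5-dihydro-1,3-oxazole | COc1cc2cc(C)c(C3=N[C@H](C(C)(C)C)CO3)cc2cc1OC | intermediate
12 | 4-bromo-1,2-dimethoxybenzene | COc1ccc(Br)cc1OC | starting material
13 | 3,4-dimethoxyphenyllithium (formed in the flask) | [Li]c1ccc(OC)c(OC)c1 | intermediate
14 | lithium (4R)-4-tert-butyl-2-[(1R)-1-(3,4-dimethoxyphenyl)-6,7-dimethoxy-3-methyl-1H-naphthalen-2-ylidene]-1,3-oxazolidin-3-ide (aza-enolate; formed in the flask) | COc1ccc([C@@H]2c3cc(OC)c(OC)cc3C=C(C)C2=C2N([Li])[C@H](C(C)(C)C)CO2)cc1OC | intermediate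
15 | (4R)-4-tert-butyl-2-[(1R,2R)-1-(3,4-dimethoxyphenyl)-6,7-dimethoxy-2,3-dimethyl-1,2-dihydronaphthalen-2-yl]-4,5-dihydro-1,3-oxazole (aryl and C2 methyl trans) | COc1ccc([C@@H]2c3cc(OC)c(OC)cc3C=C(C)[C@]2(C)C2=N[C@H](C(C)(C)C)CO2)cc1OC | intermediate
16 | (4R)-4-tert-butyl-2-[(1R,2R)-1-(3,4-dimethoxyphenyl)-6,7-dimethoxy-2,3-dimethyl-1,2-dihydronaphthalen-2-yl]-3-methyl-4,5-dihydro-1,3-oxazol-3-ium trifluoromethanesulfonate (formed in the flask) | COc1ccc([C@@H]2c3cc(OC)c(OC)cc3C=C(C)[C@]2(C)C2=[N+](C)[C@H](C(C)(C)C)CO2)cc1OC.[O-]S(=O)(=O)C(F)(F)F | intermediate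
17 | (4R)-4-tert-butyl-2-[(1R,2R)-1-(3,4-dimethoxyphenyl)-6,7-dimethoxy-2,3-dimethyl-1,2-dihydronaphthalen-2-yl]-3-methyl-1,3-oxazolidine (epimers at the aminal carbon) | COc1ccc([C@@H]2c3cc(OC)c(OC)cc3C=C(C)[C@]2(C)C2N(C)[C@H](C(C)(C)C)CO2)cc1OC | intermediate
18 | (1R,2R)-1-(3,4-dimethoxyphenyl)-6,7-dimethoxy-2,3-dimethyl-1,2-dihydronaphthalene-2-carbaldehyde | COc1ccc([C@@H]2c3cc(OC)c(OC)cc3C=C(C)[C@]2(C)C=O)cc1OC | intermediate
19 | (1R,2S)-1-(3,4-dimethoxyphenyl)-6,7-dimethoxy-2,3-dimethyl-1,2-dihydronaphthalene (aryl and C2 methyl trans) | COc1ccc([C@@H]2c3cc(OC)c(OC)cc3C=C(C)[C@H]2C)cc1OC | target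

Total step count: 9. Longest linear sequence: 9 steps (1 to 19); aryllithium 13 is made from 12 in the flask of step 6.

## Least certain steps

**Step 6 (key step).** Three processes can defeat it: lateral deprotonation of the C3 methyl group or sluggish addition to the electron-rich naphthalene; weak or reversed facial discrimination at C1; and methylation at C4 in place of C2. The fallback sets out from 6 (through 8, made as in step 4) and returns at 18. It moves stereocontrol from the bound auxiliary to an external chiral ligand.
- Acid chloride 8 is esterified with lithium 2,6-di-tert-butyl-4-methoxyphenoxide to give 2,6-di-tert-butyl-4-methoxyphenyl 6,7-dimethoxy-3-methylnaphthalene-2-carboxylate F1. This hindered aryl ester also cannot undergo 1,2-addition.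
- 13 is added to F1 in toluene at −78 °C in the presence of 1,2-dimethoxy-1,2-diphenylethane, using whichever enantiomer delivers aryl to the (1R) face (both are available, so the sense of induction can be chosen). MeI is added to the same flask and enters anti to the aryl group, giving 2,6-di-tert-butyl-4-methoxyphenyl (1R,2R)-1-(3,4-dimethoxyphenyl)-6,7-dimethoxy-2,3-dimethyl-1,2-dihydronaphthalene-2-carboxylate F2.
- LiAlH4 in THF reduces F2 to [(1R,2R)-1-(3,4-dimethoxyphenyl)-6,7-dimethoxy-2,3-dimethyl-1,2-dihydronaphthalen-2-yl]methanol F3, and a Swern oxidation of F3 gives 18.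

**Step 9.** After CO loss the rhodium alkyl is tertiary and allylic. β-Hydride elimination towards C1 (aromatisation), or slippage to an allyl complex followed by hydrogen delivery to C4 or to the other face (alkene migration, loss of the C2 configuration), can compete with direct reductive elimination. The fallback sets out from 11 and returns at 19. It avoids any excision by letting the oxazoline carbon become the C2 methyl group.
- 13 is added to 11 as in step 6, but aza-enolate 14 is quenched with t-BuOH in place of MeI and equilibrated with catalytic t-BuOK to the more stable trans isomer, (4R)-4-tert-butyl-2-[(1R,2S)-1-(3,4-dimethoxyphenyl)-6,7-dimethoxy-3-methyl-1,2-dihydronaphthalen-2-yl]-4,5-dihydro-1,3-oxazole F4.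
- The auxiliary is removed as in steps 7 and 8: MeOTf gives the N-methyloxazolinium triflate F5, NaBH4 gives the N-methyloxazolidine F6, and oxalic acid gives (1R,2S)-1-(3,4-dimethoxyphenyl)-6,7-dimethoxy-3-methyl-1,2-dihydronaphthalene-2-carbaldehyde F7.
- F7 is reduced at once with NaBH4 to [(1R,2S)-1-(3,4-dimethoxyphenyl)-6,7-dimethoxy-3-methyl-1,2-dihydronaphthalen-2-yl]methanol F8.
- MsCl/Et3N converts F8 into the methanesulfonate F9, and LiEt3BH in THF displaces the sulfonate with hydride to give 19.

**Step 1.** Methyl but-2-ynoate is a weakly activated, β-substituted dienophile, so dimerisation and oligomerisation of 3 can outrun the cycloaddition when 3 is generated quickly by iodide. The fallback sets out from 1 and returns at 4. It changes the diene precursor to one that releases 3 slowly.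
- Na2S·9H2O in EtOH/H2O converts 1 into 5,6-dimethoxy-1,3-dihydro-2-benzothiophene F10.
- H2O2 in AcOH oxidises F10 to 5,6-dimethoxy-1,3-dihydro-2-benzothiophene 2,2-dioxide F11.
- Thermolysis of F11 at about 210 °C (sealed tube, 1,2,4-trichlorobenzene) in a large excess of 2 extrudes SO2 cheletropically, keeps 3 at low concentration and gives 4. Any 5 formed by adventitious dehydrogenation joins the route at step 2.

## Further compounds

F1 | step 6 | 2,6-di-tert-butyl-4-methoxyphenyl 6,7-dimethoxy-3-methylnaphthalene-2-carboxylate | COc1cc(C(C)(C)C)c(OC(=O)c2cc3cc(OC)c(OC)cc3cc2C)c(C(C)(C)C)c1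
F2 | step 6 | 2,6-di-tert-butyl-4-methoxyphenyl (1R,2R)-1-(3,4-dimethoxyphenyl)-6,7-dimethoxy-2,3-dimethyl-1,2-dihydronaphthalene-2-carboxylate | COc1ccc([C@@H]2c3cc(OC)c(OC)cc3C=C(C)[C@]2(C)C(=O)Oc2c(C(C)(C)C)cc(OC)cc2C(C)(C)C)cc1OC
F3 | step 6 | [(1R,2R)-1-(3,4-dimethoxyphenyl)-6,7-dimethoxy-2,3-dimethyl-1,2-dihydronaphthalen-2-yl]methanol | COc1ccc([C@@H]2c3cc(OC)c(OC)cc3C=C(C)[C@]2(C)CO)cc1OC
F4 | step 9 | (4R)-4-tert-butyl-2-[(1R,2S)-1-(3,4-dimethoxyphenyl)-6,7-dimethoxy-3-methyl-1,2-dihydronaphthalen-2-yl]-4,5-dihydro-1,3-oxazole | COc1ccc([C@@H]2c3cc(OC)c(OC)cc3C=C(C)[C@H]2C2=N[C@H](C(C)(C)C)CO2)cc1OC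
F5 | step 9 | (4R)-4-tert-butyl-2-[(1R,2S)-1-(3,4-dimethoxyphenyl)-6,7-dimethoxy-3-methyl-1,2-dihydronaphthalen-2-yl]-3-methyl-4,5-dihydro-1,3-oxazol-3-ium trifluoromethanesulfonate | COc1ccc([C@@H]2c3cc(OC)c(OC)cc3C=C(C)[C@H]2C2=[N+](C)[C@H](C(C)(C)C)CO2)cc1OC.[O-]S(=O)(=O)C(F)(F)F
F6 | step 9 | (4R)-4-tert-butyl-2-[(1R,2S)-1-(3,4-dimethoxyphenyl)-6,7-dimethoxy-3-methyl-1,2-dihydronaphthalen-2-yl]-3-methyl-1,3-oxazolidine (epimers at the aminal carbon) | COc1ccc([C@@H]2c3cc(OC)c(OC)cc3C=C(C)[C@H]2C2N(C)[C@H](C(C)(C)C)CO2)cc1OC
F7 | step 9 | (1R,2S)-1-(3,4-dimethoxyphenyl)-6,7-dimethoxy-3-methyl-1,2-dihydronaphthalene-2-carbaldehyde | COc1ccc([C@@H]2c3cc(OC)c(OC)cc3C=C(C)[C@H]2C=O)cc1OC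
F8 | step 9 | [(1R,2S)-1-(3,4-dimethoxyphenyl)-6,7-dimethoxy-3-methyl-1,2-dihydronaphthalen-2-yl]methanol | COc1ccc([C@@H]2c3cc(OC)c(OC)cc3C=C(C)[C@H]2CO)cc1OC
F9 | step 9 | [(1R,2S)-1-(3,4-dimethoxyphenyl)-6,7-dimethoxy-3-methyl-1,2-dihydronaphthalen-2-yl]methyl methanesulfonate | COc1ccc([C@@H]2c3cc(OC)c(OC)cc3C=C(C)[C@H]2COS(C)(=O)=O)cc1OC
F10 | step 1 | 5,6-dimethoxy-1,3-dihydro-2-benzothiophene | COc1cc2CSCc2cc1OC
F11 | step 1 | 5,6-dimethoxy-1,3-dihydro-2-benzothiophene 2,2-dioxide | COc1cc2CS(=O)(=O)Cc2cc1OC
A1 | alternative 1 | cis-fused 4-(3,4-dimethoxyphenyl)-6,7-dimethoxy-2,3-dimethyl-3,4,4a,5,8,8a-hexahydronaphthalen-1(2H)-one | COc1ccc([C@@H]2[C@H]3CC(OC)=C(OC)C[C@H]3C(=O)[C@H](C)[C@H]2C)cc1OC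
A2 | alternative 1 | (4R,5S,6R)-4-(3,4-dimethoxyphenyl)-5,6-dimethylcyclohex-2-en-1-one (all-trans) | COc1ccc([C@@H]2C=CC(=O)[C@H](C)[C@H]2C)cc1OC
A3 | alternative 1 | 2,3-dimethoxybuta-1,3-diene | C=C(OC)C(OC)=C
A4 | alternative 2 | meso-6,7-dimethoxy-2,3-dimethyl-1,4-dihydro-1,4-epoxynaphthalene | COc1cc2c(cc1OC)[C@H]1O[C@@H]2C(C)=C1C
A5 | alternative 2 | 4,5-dimethoxy-2-(trimethylsilyl)phenyl trifluoromethanesulfonate | COc1cc(OS(=O)(=O)C(F)(F)F)c(cc1OC)[Si](C)(C)C
A6 | alternative 2 | 3,4-dimethylfuran | Cc1cocc1C
A7 | alternative 2 | (1S,2R)-6,7-dimethoxy-2,3-dimethyl-1,2-dihydronaphthalen-1-ol (hydroxyl and C2 methyl trans) | O[C@@H]1c2cc(OC)c(OC)cc2C=C(C)[C@H]1C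
A8 | alternative 2 | veratrole (1,2-dimethoxybenzene) | COc1ccccc1OC
A9 | alternative 3 | (1R,2S)-1-(3,4-dimethoxyphenyl)-2,3-dimethyl-6,7-bis(4,4,5,5-tetramethyl-1,3,2-dioxaborolan-2-yl)-1,2-dihydronaphthalene | COc1ccc([C@@H]2c3cc(B4OC(C)(C)C(C)(C)O4)c(B4OC(C)(C)C(C)(C)O4)cc3C=C(C)[C@H]2C)cc1OC
A10 | alternative 3 | 4-[(3S,4S,5Z)-4,5-dimethylocta-5-ene-1,7-diyn-3-yl]-1,2-dimethoxybenzene | COc1ccc([C@H](C#C)[C@H](C)/C(C)=C\C#C)cc1OC
A11 | alternative 3 | 1,2-bis(4,4,5,5-tetramethyl-1,3,2-dioxaborolan-2-yl)ethyne | CC1(C)OB(C#CB2OC(C)(C)C(C)(C)O2)OC1(C)C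
A12 | alternative 3 | (5R,6S)-5-(3,4-dimethoxyphenyl)-6,7-dimethyl-5,6-dihydronaphthalene-2,3-diol | COc1ccc([C@@H]2c3cc(O)c(O)cc3C=C(C)[C@H]2C)cc1OC
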